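The readings stem from a simulated flask on assumed constants; scatter was added.

The eta flask carries catalyst at 0.0400% of its starting material, less than the 0.200% of the delta run, and I take that ratio as the thing to follow.

| flask | starting material | partner | free catalyst | time |
|---|---|---|---|---|
| delta | 120 mM | 180 mM | 0.240 mM |  |
| alpha | 48.0 mM | 108 mM | 0.240 mM |  |
| gamma | 180 mM | 180 mM | 0.240 mM |  |
| beta | 120 mM | 180 mM | 0.120 mM |  |
| eta | 600 mM | 900 mM | 0.240 mM | 15 h |

| run | time / h | [target] / mM |
|---|---|---|
| delta run | 0.60 | 11.5 |
| delta run | 1.1 | 22.3 |
| delta run | 2.2 | 39.8 |
| delta run | 4.1 | 61.2 |
| delta run | 7.9 | 79.1 |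
| delta run | 15 | 93.0 |
| alpha run | 0.60 | 4.9 |
| alpha run | 1.1 | 8.9 |
| alpha run | 2.2 | 16.3 |
| alpha run | 4.1 | 27.1 |
| alpha run | 7.9 | 36.1 |
| alpha run | 15 | 39.8 |
| gamma run | 0.60 | 20.1 |
| gamma run | 1.1 | 32.5 |
| gamma run | 2.2 | 58.3 |
| gamma run | 4.1 | 84.8 |
| gamma run | 7.9 | 111.2 |
| gamma run | 15 | 125.0 |
| beta run | 0.60 | 6.0 |
| beta run | 1.1 | 12.0 |
| beta run | 2.2 | 23.3 |
| beta run | 4.1 | 37.5 |
| beta run | 7.9 | 57.2 |
| beta run | 15 | 69.1 |

(standard deviation of a reading: 1 mM)

1. how the opening rate goes with [starting material] round the charge of the delta run: the exponent of the rate at two percent of starting material gone to target (one fixed amount of target, the same in the runs compared)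
2. how the opening rate goes with [partner] round the charge of the delta run: the exponent of the rate at two percent of starting material gone to target
3. the alpha run starts with 72.0 mM less of starting material and of partner than the delta run, and with no target. Compared where both hold the same amount of starting material, once fifteen percent of what the alpha run was charged with has turned into target, is the alpha run faster, slower or alike (within a tenth)?
4. target in the eta run at 15 h, as a share of the starting material charged

- Overall: starting material + partner -> target, with free catalyst as catalyst.
- Constant volume, constant temperature.
- The analysis sees a species whether free or bound.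
- "The second partner" is partner.
- An order is taken over about fifteen percent of the charge, up and down.

Starting material is the limiting reagent in eta, 600 mM against 900 mM of partner, so I keep its ledger. Each mM is either target, still starting material, or held on catalyst, and that last entry cannot pass 0.240 mM, a correction I drop. Two entries remain, and I write u = ln(charge / c(starting material)) for the first-order exposure.

The delta run opens at 0.187 /h of exposure, pseudo-first-order, but between its last two readings it makes 0.0585 /h, so by my reading 68.7% of its catalyst has stopped working at exposure 1.28.

I assume that catalyst is lost in proportion to c(target) as it works in proportion to c(starting material). Summed over the run, the catalyst lost equals σ × charge × (u − 1 + exp(−u)), where σ is the spending ratio, a selectivity factor: catalyst lost per unit of exposure for each mM of target present. The delta reading gives 0.00245. The same reading on the gamma run, at exposure 1.07, gives 0.00267.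

The books close when the catalyst lost equals the catalyst charged. For eta that asks u − 1 + exp(−u) = 0.163, and the series gives a stopping exposure of 0.626. The ledger then reads 46.5% of the charge as target, 279 mM, and 321 mM of starting material left. Reaching that takes about 3.35 h at the opening pace, and the last gap shrinks with a time constant of 1.88 h, so the sum stands shorter than 15 h, and I commit to the stop.

The forecast gives 0.95 and 0.03 for the orders in starting material and partner, faster for the alpha comparison and 49% for eta, above my figure, on the view that “the catalyst is dying, with a lifetime of roughly 14 h” together with target inhibition.

The simulation gives 46.6% of the starting material charged as target in eta at 15 h, with orders 0.91 in starting material and 0.11 in partner, and the alpha run faster.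

    free catalyst + starting material → catalyst-substrate complex (878.4 /M/h)
    catalyst-substrate complex + partner → target + free catalyst (4824 /M/h)
    free catalyst + target → spent catalyst + target (2.178 /M/h)

The step that spends free catalyst runs on target, and a fit with the partner lost in pairs leaves a root mean square residual of 3.9 in units of the scatter, against 1.1 for these steps. Putting 0.00245 on the eta result, exposure 0.627 reckons to 0.237 mM of the 0.240 mM lost, and on the gamma run, the exposure of 1.19 read at 15 h reckons to 0.217 mM of its 0.240 mM lost.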